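**Retrosynthetic overview**
- Side-chain numbering: C1'' (CH2 on C8), C2'' (CHOH), C3'' (CMe2OH). The key cut is C8–C1''. Ring A C8 is an enol (donor) carbon, and O7 and O2'' are 1,4-related, so the partner has to be a reversed-polarity a2 (enolonium-type) synthon, ⁺CH2–CH(OH)–CMe2OH. The reagent is (S)-2-(oxiran-2-yl)propan-2-ol, which brings the C2'' stereocentre with it.
- (2S)-6-Prenylnaringenin comes from (2S)-naringenin and prenol by Friedel–Crafts C6-prenylation; C2 is taken from the chiral pool.
- The epoxy alcohol comes from methyl (S)-glycidate and two equivalents of MeMgBr.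
- No ring is built: rings A, C and B are bought with naringenin and the oxirane with the glycidate.

Assumption: (2S)-naringenin and methyl (S)-glycidate are bought in high enantiomeric purity, and their ee is checked by chiral HPLC or GC before use.

**Step 1**
Reactants: 1 methyl (S)-glycidate; 2 methylmagnesium bromide
Product: 4 (S)-2-(oxiran-2-yl)propan-2-ol, via (S)-1-(oxiran-2-yl)ethanone 3 (not isolated)
Conditions: MeMgBr (2.2 equiv), THF, −78 → −30 °C; Na2SO4·10H2O quench, filter, distil
Reagents that add atoms: methylmagnesium bromide (compound 2), C[Mg]Br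
Why: Double Grignard addition to the ester (through ketone 3) is faster at low temperature than epoxide opening, and the stereocentre is an oxirane carbon that is never a reacting centre and does not enolise, so the (S) configuration of 1 passes unchanged into 4.

**Step 2**
Reactants: 5 (2S)-naringenin; 6 3-methylbut-2-en-1-ol (prenol)
Product: 7 (2S)-6-prenylnaringenin
Conditions: prenol (3 equiv), ZnCl2 (4 equiv), EtOAc, 40 °C; SiO2 chromatography to remove regioisomeric and bis-prenylated material
Reagents that add atoms: 3-methylbut-2-en-1-ol (compound 6), CC(C)=CCO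
Why: Lewis-acid-mediated Friedel–Crafts C-prenylation, in which ZnCl2 ionises prenol to the prenyl cation and the phloroglucinol-type ring A is attacked mainly at C6 (a known reaction type for naringenin; expect only about a quarter to a third of the C6 isomer, from memory); no stereocentre is made, and C2 should survive because the medium is non-basic (flavanones racemise by base-induced ring opening to the chalcone).

**Step 3**
Reactants: 7 (2S)-6-prenylnaringenin; 4 (S)-2-(oxiran-2-yl)propan-2-ol
Product: 8 (2S)-5,7-dihydroxy-8-[(2S)-2,3-dihydroxy-3-methylbutyl]-2-(4-hydroxyphenyl)-6-(3-methylbut-2-en-1-yl)chroman-4-one (target)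
Conditions: 4 (2 equiv), Sc(OTf)3 (20 mol%), 2,6-di-tert-butylpyridine (40 mol%), (CF3)2CHOH/CH2Cl2 1:4, 0 °C → rt
Reagents that add atoms: (S)-2-(oxiran-2-yl)propan-2-ol (compound 4), CC(C)(O)[C@@H]1CO1
Why: Proposed new method: a Friedel–Crafts hydroxyalkylation in which the ring A enol carbon C8 (the only free activated position once C6 is prenylated) opens epoxy alcohol 4 at its terminal CH2, so the epoxide acts as the reversed-polarity a2 (enolonium-type) partner; Sc(OTf)3 chelated between the tertiary OH and the oxirane oxygen should direct SN2-type attack to the distal primary carbon, the hydrogen-bonding fluoro alcohol should mask the phenol oxygens (C- over O-alkylation), and the hindered pyridine buffers triflic acid so the prenyl group is not cyclised; no bond to C2'' is broken, so its (S) configuration comes directly from 4, and C2 is untouched under non-basic conditions; the closest known reaction types are the Lewis-acid- or hexafluoroisopropanol-promoted arylative ring opening of epoxides by phenols and indoles, the distal (C3-selective) opening of chelated 2,3-epoxy alcohols, and the Sc(OTf)3-catalysed C-glycosylation of unprotected phloroglucinol-type flavanones.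

**Compound list**
1 | methyl (S)-glycidate, methyl (2S)-oxirane-2-carboxylate | COC(=O)[C@@H]1CO1 | starting material
2 | methylmagnesium bromide | C[Mg]Br | starting material
3 | (S)-1-(oxiran-2-yl)ethanone | CC(=O)[C@@H]1CO1 | intermediate (not isolated)
4 | (S)-2-(oxiran-2-yl)propan-2-ol | CC(C)(O)[C@@H]1CO1 | intermediate
5 | (2S)-naringenin, (2S)-5,7-dihydroxy-2-(4-hydroxyphenyl)chroman-4-one | O=C1C[C@@H](c2ccc(O)cc2)Oc2cc(O)cc(O)c12 | starting material
6 | 3-methylbut-2-en-1-ol (prenol) | CC(C)=CCO | starting material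
7 | (2S)-6-prenylnaringenin, (2S)-5,7-dihydroxy-2-(4-hydroxyphenyl)-6-(3-methylbut-2-en-1-yl)chroman-4-one | CC(C)=CCc1c(O)cc2c(c1O)C(=O)C[C@@H](c1ccc(O)cc1)O2 | intermediate
8 | (2S)-5,7-dihydroxy-8-[(2S)-2,3-dihydroxy-3-methylbutyl]-2-(4-hydroxyphenyl)-6-(3-methylbut-2-en-1-yl)chroman-4-one | CC(C)=CCc1c(O)c(C[C@H](O)C(C)(C)O)c2c(c1O)C(=O)C[C@@H](c1ccc(O)cc1)O2 | target

**Totals**
Total step count: 3. Longest linear sequence: 2 steps (5 → 7 → 8, or 1 → 4 → 8).

**Steps most likely to fail, with fallbacks**

Step 3 is the highest risk: O-alkylation, prenyl cyclisation to a chroman, or no reaction. The fallback sets out from 7 and comes back at 8, and inverts the polarity assignment so that C8 becomes the acceptor and the side-chain carbonyl carbon an acyl anion.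
- Treat 7 with N,N-dimethylmethyleneiminium iodide (MeCN, rt); only C8 is free on ring A, giving the Mannich base (2S)-8-[(dimethylamino)methyl]-6-prenylnaringenin F1.
- Heat F1 with ethyl glyoxylate, 3-benzyl-5-(2-hydroxyethyl)-4-methylthiazolium chloride (20 mol%) and Et3N in dioxane at 70 °C. Loss of dimethylamine gives the ortho-quinone methide (2S)-5-hydroxy-2-(4-hydroxyphenyl)-8-methylidene-6-prenyl-2,3-dihydrochromene-4,7-dione F2 (not isolated).
- The carbene-derived Breslow intermediate of the glyoxylate attacks the exocyclic CH2 of F2 (Stetter-type addition to a quinone methide) to give the α-keto ester ethyl 3-[(2S)-5,7-dihydroxy-2-(4-hydroxyphenyl)-4-oxo-6-prenylchroman-8-yl]-2-oxopropanoate F3.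
- A ketoreductase chosen from a panel for (S)-delivery (NADPH, glucose, glucose dehydrogenase, pH 7, 30 °C) sets C2'' in the hydroxy ester ethyl (2S)-3-[(2S)-5,7-dihydroxy-2-(4-hydroxyphenyl)-4-oxo-6-prenylchroman-8-yl]-2-hydroxypropanoate F4.
- Excess MeMgBr 2 (7 equiv, THF, −78 → −20 °C) converts the ester into the tertiary carbinol and returns 8. The phenols are magnesium salts at this point, which should deactivate the C4 ketone as a vinylogous carboxylate; this chemoselectivity is the weak point of the fallback.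

Step 2 is the next risk: low yield, a C6/C8 mixture, and possible erosion of C2. The fallback sets out from 5 and comes back at 7, with C6 fixed by a sigmatropic shift.
- TBSCl and imidazole (DMF, 0 °C) silylate the two non-chelated phenols to give (2S)-7-(tert-butyldimethylsilyloxy)-2-[4-(tert-butyldimethylsilyloxy)phenyl]-5-hydroxychroman-4-one F5.
- Mitsunobu O-allylation of the chelated 5-OH (allyl alcohol, PPh3, DIAD, THF, 0 °C → rt) gives (2S)-5-(allyloxy)-7-(tert-butyldimethylsilyloxy)-2-[4-(tert-butyldimethylsilyloxy)phenyl]chroman-4-one F6.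
- Aromatic Claisen rearrangement (europium tris(6,6,7,7,8,8,8-heptafluoro-2,2-dimethyloctane-3,5-dionate), Eu(fod)3, 10 mol%, chlorobenzene, 110 °C) can only deliver the allyl group to C6 and gives (2S)-6-allyl-7-(tert-butyldimethylsilyloxy)-2-[4-(tert-butyldimethylsilyloxy)phenyl]-5-hydroxychroman-4-one F7.
- Cross-metathesis with 2-methyl-2-butene (second-generation Grubbs catalyst 5 mol%, CH2Cl2, 40 °C) gives (2S)-7-(tert-butyldimethylsilyloxy)-2-[4-(tert-butyldimethylsilyloxy)phenyl]-5-hydroxy-6-(3-methylbut-2-en-1-yl)chroman-4-one F8.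
- HF·pyridine (THF, 0 °C) removes both silyl groups and returns 7.

Step 1 is the lowest risk of the three: the Grignard reagent or MgBr2 may open the epoxide. The fallback sets out from 1 and comes back at 4, with the oxirane masked as a bromohydrin during the addition.
- LiBr and AcOH (THF, rt) open 1 at C3 to give methyl (R)-3-bromo-2-hydroxypropanoate F9; the descriptor changes only because CH2Br outranks the ester, the geometry is the same.
- MeMgBr 2 (3.3 equiv, THF, −78 → 0 °C) gives (R)-1-bromo-3-methylbutane-2,3-diol F10.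
- K2CO3 in MeOH at 0 °C closes the secondary alkoxide onto CH2Br and returns 4 with C2 untouched throughout.

**Further compounds**
F1 | step 3 | (2S)-8-[(dimethylamino)methyl]-6-prenylnaringenin | CC(C)=CCc1c(O)c(CN(C)C)c2c(c1O)C(=O)C[C@@H](c1ccc(O)cc1)O2
F2 | step 3 | (2S)-5-hydroxy-2-(4-hydroxyphenyl)-8-methylidene-6-prenyl-2,3-dihydrochromene-4,7-dione | CC(C)=CCC1=C(O)C2=C(C(=C)C1=O)O[C@H](c1ccc(O)cc1)CC2=O
F3 | step 3 | ethyl 3-[(2S)-5,7-dihydroxy-2-(4-hydroxyphenyl)-4-oxo-6-prenylchroman-8-yl]-2-oxopropanoate | CC(C)=CCc1c(O)c(CC(=O)C(=O)OCC)c2c(c1O)C(=O)C[C@@H](c1ccc(O)cc1)O2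
F4 | step 3 | ethyl (2S)-3-[(2S)-5,7-dihydroxy-2-(4-hydroxyphenyl)-4-oxo-6-prenylchroman-8-yl]-2-hydroxypropanoate | CC(C)=CCc1c(O)c(C[C@H](O)C(=O)OCC)c2c(c1O)C(=O)C[C@@H](c1ccc(O)cc1)O2
F5 | step 2 | (2S)-7-(tert-butyldimethylsilyloxy)-2-[4-(tert-butyldimethylsilyloxy)phenyl]-5-hydroxychroman-4-one | O=C1C[C@@H](c2ccc(O[Si](C)(C)C(C)(C)C)cc2)Oc2cc(O[Si](C)(C)C(C)(C)C)cc(O)c12
F6 | step 2 | (2S)-5-(allyloxy)-7-(tert-butyldimethylsilyloxy)-2-[4-(tert-butyldimethylsilyloxy)phenyl]chroman-4-one | C=CCOc1cc(O[Si](C)(C)C(C)(C)C)cc2c1C(=O)C[C@@H](c1ccc(O[Si](C)(C)C(C)(C)C)cc1)O2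
F7 | step 2 | (2S)-6-allyl-7-(tert-butyldimethylsilyloxy)-2-[4-(tert-butyldimethylsilyloxy)phenyl]-5-hydroxychroman-4-one | C=CCc1c(O[Si](C)(C)C(C)(C)C)cc2c(c1O)C(=O)C[C@@H](c1ccc(O[Si](C)(C)C(C)(C)C)cc1)O2
F8 | step 2 | (2S)-7-(tert-butyldimethylsilyloxy)-2-[4-(tert-butyldimethylsilyloxy)phenyl]-5-hydroxy-6-(3-methylbut-2-en-1-yl)chroman-4-one | CC(C)=CCc1c(O[Si](C)(C)C(C)(C)C)cc2c(c1O)C(=O)C[C@@H](c1ccc(O[Si](C)(C)C(C)(C)C)cc1)O2
F9 | step 1 | methyl (R)-3-bromo-2-hydroxypropanoate | COC(=O)[C@@H](O)CBr
F10 | step 1 | (R)-1-bromo-3-methylbutane-2,3-diol | CC(C)(O)[C@@H](O)CBr
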